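All runs were generated by integration for substances that don't exist; noise was put on by code.

Late in the larch run X stopped moving. That run was this very flask, with 31 mM of G. From 30.0 min to 90.0 min X read 3.3%, 4.5% and 3.9%, with no trend beyond the scatter. So I carried one number: the plateau concentration cX, the mean of those late shares times the charge, 1.21 mM.

all flasks: G 31 mM
- larch: the very flask that is asked about, followed so far
- flask: time 3.0 h

- larch (time / min: D / %, X / %, G / %): 8.00: 22.3, 10.1, 68.4; 12.0: 38.6, 7.7, 51.8; 20.0: 69.6, 8.5, 19.9; 30.0: 95.0, 3.3, 0.1; 50.0: 94.3, 4.5, 0; 90.0: 95.8, 3.9, 0.4

(each reading ± 1 percentage point)

- what is said of D includes Q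
- Q, G is a solid; its amount is given per volume of the solution
- on the list of suspects stand: X <-> D; Q <-> D; G <-> X
- at the start none of G is in solution
- what has only dissolved of G counts as not reacted
- the reaction counts as stopped when no species that holds the G changes by six tenths of a point or more over the second half of the time
- X means what is dissolved; the solid is not counted in it

- why nothing more happens at 3.0 h, or that something still does (for what has run out or reacted, a solid counts together with what of it has only dissolved) (it is still moving / forward and back rates have come level / all of G has reacted)
- how much D there is at 3.0 h, in percent of the G charged
- how much X there is at 3.0 h, in percent of the G charged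

I went through the run slowly. At the start the flask held solid G and nothing dissolved. G then entered solution as X, and X passed on to D: at 8.00 min D already read twice X. In the middle G fell in a nearly straight line, about 1.25 mM/min from 8.00 min to 20.0 min. I read that as zero order in G, while cX stayed between 2.39 mM and 3.13 mM. At 30.0 min G read 0.1% and X had dropped to its plateau. I assumed that crystals Q stood by then and held dissolved D, and X beside it, at fixed concentrations. So I expected level rates at 3.0 h, with 3.90% of X and 96.1% of D.

The forecast gave forward and back rates have come level, with 95.6% of D and 4.3% of X, slightly more X than my figure. It said: “this is a balance, not exhaustion of substrate”.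

The flask gave 95.6% of D and 4.37% of X, and the ending was: forward and back rates have come level. A charge of 14.5 mM of G, with the rest held, moved the answer for X by 5 points, and a change of charge that far would make this forecast wrong. My plateau cX of 1.21 mM, itself a reading with its scatter, stood for 0.47 percentage points less X than the flask gave, a gap smaller than the scatter of one reading.

    X ⇌ D (K = 4.06, k = 0.916 /min)
    Q ⇌ D, rate k2*(cs2 - [D]) while solid is left; crystals form when [D] > cs2 (solubility = 5.50 mM, k = 1.88 /min)
    G ⇌ X, rate k3*(cs3 - [X]) while solid is left; crystals form when [X] > cs3 (solubility = 14.0 mM, k = 0.104 /min)

In the neighbour flask with 12 mM of G, the same plateau cX gives 10.1% of X, provided crystals stand. That flask gave 11.3% of X at 3.0 h, beside 42.9% of Q.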